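3 questions stand on the south flask, and 2 amounts in its readings answer them: left-handed product made and left-handed substrate lost.

| setting | south | west | flask |
|---|---|---|---|
| left-handed substrate | 0.10 M | 0.10 M | 0.10 M |
| right-handed substrate | 0.10 M | 0.10 M | 0.10 M |
| coupling partner | 0.30 M (in portions, 3) | 0.45 M (in portions, 3) | 0.300 M (in portions, 3) |
| remark | the very flask that is asked about, followed so far; portions every 15 h | run made earlier; portions every 15 h | the portions of coupling partner follow each other after 15 h, the first at the start |
| time |  |  | 6.0 d |

| run | time / d | left-handed product / % | left-handed substrate / % |
|---|---|---|---|
| south | 0.208 | 0.3 | 49.5 |
| south | 0.333 | 1.6 | 49.5 |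
| south | 0.625 | 0.8 | 48.9 |
| south | 1.25 | 4.2 | 47.2 |
| south | 2.50 | 11.5 | 42.0 |
| west | 0.208 | 0.6 | 49.2 |
| west | 0.333 | 0.8 | 49.3 |
| west | 0.625 | 2.0 | 48.6 |
| west | 1.25 | 6.2 | 45.6 |
| west | 2.50 | 16.4 | 38.6 |

(standard deviation of a reading: 0.3 percentage points)

- which holds at 6.0 d: what has brought the reaction to rest, or that it has not come to rest (the coupling partner has run out first / all of the left-handed substrate has reacted / forward and back rates have come level / it is still moving)
- amount of left-handed product at 6.0 d, in percent of the left-handed substrate and right-handed substrate together charged
- amount of left-handed product if the flask were left three thousand times as long, in percent of the left-handed substrate and right-handed substrate together charged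

- coupling partner is single-handed; left-handed substrate and right-handed substrate are mirror images of each other, charged as a racemate, each of them at the stated concentration
- the numbers in the tables scatter by 0.3 percentage points (one standard deviation)
- the reaction counts as stopped when no species that holds the left-handed substrate and right-handed substrate together changes by six tenths of a point or more over the second half of the time
- the handed part of coupling partner does not stay in what it makes, so the products of the two hands are mirror images too

At 2.50 d the south flask holds 11.5% of left-handed product but has lost 8.00% of left-handed substrate, less than the product made, so right-handed substrate is feeding the left. I take the two substrates as level. The substrate reacted is then 2 times the left-handed loss, and the left share (the selectivity) reads 71.9%: left-handed product made over substrate reacted. West reads 71.9%, though a scatter of 0.3 percentage points on that loss leaves both rough.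

After the last portion, between 1.25 d and 2.50 d, the south flask's left-handed substrate falls at 0.0934 d⁻¹. Held there, 0.327 lifetimes remain to 6.0 d, leaving 30.3% of left-handed substrate, and the left share gives 28.3% of left-handed product. Over the second half that substrate still falls 9.8 points, outside the margin for rest in the conditions above, so I say it is moving. The partner charge is 1.50 times both substrates together, so if the products stay as made, the end holds 71.9% of left-handed product.

The forecast says it is still moving, 26% (23% to 29%) and 50% (44% to 72%), both numbers lower than mine, and for the long-run number it argues: “Because the products are mirror images, true equilibrium must be racemic.”

The simulation gives: it is still moving, 25.0% of left-handed product, and 75.5% in the long run.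

    coupling partner + left-handed substrate → left-handed product (k = 0.0209 L mol⁻¹ h⁻¹)
    coupling partner + right-handed substrate → right-handed product (k = 0.00668 L mol⁻¹ h⁻¹)
    left-handed substrate ⇌ right-handed substrate (k = 0.0791 h⁻¹)
    coupling partner ⇌ dormant form (K = 0.420, k = 0.00279 h⁻¹)

The south flask is not at rest: by 60.0 d its left-handed product goes from 25.0% to 68.0% and its left-handed substrate from 33.1% to 4.96%. Right-handed product then stands at 22.0%, a left share of 75.5% against my reading of 71.9%. In a neighbour flask with 0.75 M of coupling partner, 17.5% and 18.3% of the substrates stand at 6.0 d, so the left share gives 46.2% of left-handed product; that neighbour flask computes to 48.1%.

The data were generated by integration from invented constants.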